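**Retrosynthetic overview**

- The target is 3-docosyl-5-methoxy-2-methyl-1,4-benzoquinone, with ring atoms numbered C1(=O), C2(OMe), C3(H), C4(=O), C5(Me), C6(docosyl). The methyl ether is cut first (vinylogous ester of the 2-hydroxyquinone), then the C1 oxygen (oxidation of a resorcinol at C1, the only free position para to a hydroxyl).
- Feature the plan rests on: the oxygens on C2 and C4 are 1,3-related across C3–H, the methyl sits on C5 beside C4 and the chain on C6. This is the pattern of a 4-methyl-5-alkylcyclohexane-1,3-dione.
- Key disconnection of the only ring (six-membered carbocycle): bonds C5–C6 (Michael) and C3–C4 (Claisen). The enone (E)-hexacos-3-en-2-one supplies C3, C2, C1, C6 and the chain; dimethyl methylmalonate supplies C4, C5 and the C-methyl (four ring carbons plus two).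
- The enone comes in one step from tetracos-1-ene and but-3-en-2-one by cross-metathesis.
- Ring order: the carbocycle is closed in step 2, decarboxylated in step 3, aromatised in step 4, oxidised in step 5 and O-methylated in step 6.

Key step: step 2

Assumption: tetracos-1-ene is taken as the commercially available C24 α-olefin; the cyclohexanedione intermediates are carried as racemic diastereomer mixtures, which is acceptable because all their stereocentres vanish on aromatisation and the target is achiral.

**Route**

Step 1
Reactants: 1 tetracos-1-ene; 2 but-3-en-2-one
Product: 3 (E)-hexacos-3-en-2-one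
Conditions: 2 (3 equiv), second-generation Grubbs catalyst RuCl2(=CHPh)(H2IMes)(PCy3) (2 mol %), CH2Cl2, 40 °C
Reagents that add atoms: none
Why: Olefin cross-metathesis: the terminal alkene engages the ruthenium alkylidene readily while the electron-poor vinyl ketone does not homodimerise, so an excess of 2 should channel 1 (and any homodimer of 1, by secondary metathesis) to the cross product, formed as the conjugated (E)-enone under thermodynamic control with loss of ethene.

Step 2
Reactants: 3 (E)-hexacos-3-en-2-one; 4 dimethyl methylmalonate
Product: 6 methyl 6-docosyl-1-methyl-2,4-dioxocyclohexane-1-carboxylate (racemic diastereomer mixture), via acyclic Michael adduct 5 (not isolated)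
Conditions: NaOMe (1.2 equiv), MeOH–THF, reflux; then aq HCl, 0 °C
Reagents that add atoms: none
Why: Methoxide deprotonates 4 and the tertiary malonate carbanion adds 1,4 to the β-carbon of 3 to give keto diester 5 (bond C5–C6 of the later quinone); the equilibrating base then forms the enolate at the terminal CH3 of the methyl ketone, which attacks one ester carbonyl and expels methoxide (bond C3–C4), a Claisen acylation of Dieckmann type. The closest known reaction is the classical malonate/alk-3-en-2-one Michael–Claisen annulation used for 5-alkylcyclohexane-1,3-diones and 5-alkylresorcinols. The six-membered carbocycle closes in a 6-exo-trig mode (enolate carbon onto an exocyclic ester C=O); the other ketone enolate, at the internal CH2, could only close a four-membered ring and stays unproductive. Two stereocentres arise (the quaternary C1 and C6 of 6); nothing controls them, the racemic diastereomer mixture is accepted, and both are removed by decarboxylation and aromatisation. The step needs conjugate rather than direct carbonyl addition and ring closure through the ketone methyl; both are secured because every event before cyclisation is reversible under NaOMe in methanol, whereas the cyclic product is withdrawn as its 1,3-dionate (pKa near 5). The same enolate shields the ketone beside the quaternary carbon from retro-Claisen attack by methoxide.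

Step 3
Reactants: 6 methyl 6-docosyl-1-methyl-2,4-dioxocyclohexane-1-carboxylate
Product: 8 5-docosyl-4-methylcyclohexane-1,3-dione (racemic diastereomer mixture), via keto acid 7 (not isolated)
Conditions: aq NaOH, MeOH–THF, reflux; then aq HCl to pH 1, 70 °C
Reagents that add atoms: none
Why: Ester saponification followed by decarboxylation of the β-keto acid: hydroxide delivers the carboxyl oxygen of 7, which leaves again as CO2 once acidification releases the adjacent ketone from the dionate and the cyclic six-membered decarboxylation transition state becomes available; the two stereocentres of 8 (C4 is epimerisable) remain an unimportant mixture.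

Step 4
Reactants: 8 5-docosyl-4-methylcyclohexane-1,3-dione
Product: 9 5-docosyl-4-methylbenzene-1,3-diol
Conditions: 10% Pd/C, p-cymene, reflux, slow N2 stream
Reagents that add atoms: none
Why: Catalytic dehydrogenation (aromatisation): the dione stands only one H2 below the resorcinol, and palladium-mediated loss of H2 across C4–C5 or C5–C6 of the enolised ring, followed by tautomerisation, is driven by the gain of aromaticity and by sweeping the hydrogen out; both stereocentres are erased here.

Step 5
Reactants: 9 5-docosyl-4-methylbenzene-1,3-diol
Product: 10 3-docosyl-5-hydroxy-2-methylcyclohexa-2,5-diene-1,4-dione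
Conditions: (KSO3)2NO (2.5 equiv), aq KH2PO4, methyltrioctylammonium chloride (cat.), CH2Cl2–H2O, 20 °C
Reagents that add atoms: potassium nitrosodisulfonate, [K+].[K+].[O-]S(=O)(=O)N([O])S(=O)(=O)[O-]
Why: Teuber oxidation: the nitroxyl radical removes the phenolic hydrogen, a second equivalent couples at the ring carbon para to that oxygen and loss of imidodisulfonate leaves the new carbonyl; in 9 the position para to the 3-OH (C6) is free while the position para to the 1-OH is blocked by the methyl, so oxidation should converge on the 2-hydroxy-1,4-quinone, of which the 4-hydroxy-1,2-quinone is merely a tautomer.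

Step 6
Reactants: 10 3-docosyl-5-hydroxy-2-methylcyclohexa-2,5-diene-1,4-dione
Product: 11 3-docosyl-5-methoxy-2-methylcyclohexa-2,5-diene-1,4-dione (target)
Conditions: MeOH–CH2Cl2, H2SO4 (cat.), 40 °C
Reagents that add atoms: methanol, CO
Why: Vinylogous Fischer esterification: the 2-hydroxyquinone is a vinylogous carboxylic acid, so acid-catalysed addition of methanol at the hydroxyl-bearing carbon and loss of water should give the methyl ether, the para-quinone with the methoxy group on C2 being the thermodynamically preferred isomer under these equilibrating conditions.

**Compound list**

1 | tetracos-1-ene | C=CCCCCCCCCCCCCCCCCCCCCCC | starting material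
2 | but-3-en-2-one | CC(=O)C=C | starting material
3 | (E)-hexacos-3-en-2-one | CC(=O)/C=C/CCCCCCCCCCCCCCCCCCCCCC | intermediate
4 | dimethyl methylmalonate (dimethyl 2-methylpropanedioate) | COC(=O)C(C)C(=O)OC | starting material
5 | dimethyl 2-methyl-2-(2-oxohexacosan-4-yl)propanedioate (racemic) | CC(=O)CC(CCCCCCCCCCCCCCCCCCCCCC)C(C)(C(=O)OC)C(=O)OC | intermediate
6 | methyl 6-docosyl-1-methyl-2,4-dioxocyclohexane-1-carboxylate (racemic diastereomer mixture) | COC(=O)C1(C)C(=O)CC(=O)CC1CCCCCCCCCCCCCCCCCCCCCC | intermediate
7 | 6-docosyl-1-methyl-2,4-dioxocyclohexane-1-carboxylic acid (racemic diastereomer mixture) | OC(=O)C1(C)C(=O)CC(=O)CC1CCCCCCCCCCCCCCCCCCCCCC | intermediate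
8 | 5-docosyl-4-methylcyclohexane-1,3-dione (racemic diastereomer mixture) | CC1C(=O)CC(=O)CC1CCCCCCCCCCCCCCCCCCCCCC | intermediate
9 | 5-docosyl-4-methylbenzene-1,3-diol | Cc1c(O)cc(O)cc1CCCCCCCCCCCCCCCCCCCCCC | intermediate
10 | 3-docosyl-5-hydroxy-2-methylcyclohexa-2,5-diene-1,4-dione | CCCCCCCCCCCCCCCCCCCCCCC1=C(C)C(=O)C=C(O)C1=O | intermediate
11 | 3-docosyl-5-methoxy-2-methylcyclohexa-2,5-diene-1,4-dione | CCCCCCCCCCCCCCCCCCCCCCC1=C(C)C(=O)C=C(OC)C1=O | target

**Step count and risks**

Total step count: 6. Longest linear sequence: 6 steps (1 to 11).

Steps most likely to fail:

1. Step 2 (key annulation). The tertiary methylmalonate carbanion may add slowly and reversibly, so that base-induced self-condensation of the enone or stalling at the open-chain stage competes with ring closure. Fallback, setting out from 3: the annulation is run with unsubstituted dimethyl malonate (NaOMe, MeOH–THF, reflux), whose secondary carbanion adds readily, to give methyl 6-docosyl-2,4-dioxocyclohexane-1-carboxylate F1. Its dianion (LiN(iPr)2, 2.2 equiv, THF, −78 °C) is then methylated with MeI (1.0 equiv) at the ester-bearing ring carbon, the more basic terminus of the dianion, which returns to the route at 6.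

2. Step 4 (dehydrogenation). Hydrogen set free on palladium may be transferred back to the enolised dione, causing reduction or hydrogenolytic loss of one oxygen, and conversion may stay incomplete at the tolerated temperature. Fallback, setting out from 8: bromination with Br2 (1 equiv) in DMF at 0 °C should give 2-bromo-5-docosyl-4-methylcyclohexane-1,3-dione F2. Heating the same solution to 100–150 °C lets the HBr present move the bromine to a ring carbon α to one carbonyl, from where dehydrobromination and tautomerisation lead to the resorcinol, returning at 9.

3. Step 5 (radical oxidation). Transfer of the waxy resorcinol to the aqueous radical may be poor, and over-oxidation, oxidative coupling or attack at the carbon between the two hydroxyls may erode the electron-rich substrate and the hydroxyquinone formed. Fallback, setting out from 9: azo coupling with benzenediazonium chloride (aq NaOH–THF, 0 °C) at the free position para to a hydroxyl should give 5-docosyl-4-methyl-6-[(E)-phenyldiazenyl]benzene-1,3-diol F3. Reductive cleavage with Na2S2O4 should give 4-amino-5-docosyl-6-methylbenzene-1,3-diol F4. FeCl3 in dilute aqueous HCl then oxidises the para-aminophenol unit and hydrolyses the nitrogen off, returning at 10.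

**Further compounds**

F1 | step 2 | methyl 6-docosyl-2,4-dioxocyclohexane-1-carboxylate | COC(=O)C1C(=O)CC(=O)CC1CCCCCCCCCCCCCCCCCCCCCC
F2 | step 4 | 2-bromo-5-docosyl-4-methylcyclohexane-1,3-dione | CC1C(=O)C(Br)C(=O)CC1CCCCCCCCCCCCCCCCCCCCCC
F3 | step 5 | 5-docosyl-4-methyl-6-[(E)-phenyldiazenyl]benzene-1,3-diol | Cc1c(O)cc(O)c(/N=N/c2ccccc2)c1CCCCCCCCCCCCCCCCCCCCCC
F4 | step 5 | 4-amino-5-docosyl-6-methylbenzene-1,3-diol | Cc1c(O)cc(O)c(N)c1CCCCCCCCCCCCCCCCCCCCCC
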